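**Plan**

- Ring numbering: C1 (quaternary stereocentre, CH3 and farnesyl), C2 (C=O), C3 (C–CH3), C4 (C–OH), C5 (C–CO2H), C6 (C–CH3).
- Retrosynthetic cuts, in order: the ester of a protected C5 carboxyl; the ring bond C5=C6 (aldol–dehydration); C6=O back to a vinyl group; C5–CO2R and C3–C4 (dianion carboxylation, aldol); C1–C2; C1–B; then the C–C bonds of an (E)-allylic alcohol down to farnesyl bromide.
- Enabling feature: C1 is bonded to the carbonyl carbon C2 and carries the CH3/CH2 pair of a former (E)-trisubstituted alkene. C1–C2 can therefore come from a tertiary allylic C1–B bond by a stereoretentive boron-to-carbon shift onto a propenylidene carbenoid, and the C1–B bond from SN2′ borylation of that alkene.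
- Forward order: the chain is joined first (farnesyl bromide → skipped enyne → (E)-allylic carbonate → tertiary allylboronate → ethyl ketone → β-diketone → β,δ-diketo ester → triketo ester). The only ring, the C1–C6 carbocycle, closes in the penultimate step by C5→C6 aldol–dehydration.
- Stereochemistry: the single stereocentre C1 is set as a C–B bond by copper-catalysed enantioselective SN2′ borylation (ligand control on the (E)-alkene), carried into C1–C2 with retention, and is quaternary and non-epimerisable afterwards. The chain (E)-alkenes come from farnesyl bromide and from syn-carboalumination.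

Key step: step 7

Assumption: the target is written as its 4-hydroxy-2-oxo tautomer; the cross-conjugated vinylogous acid is taken to settle into this hydrogen-bonded enol form by itself, so no step is spent on tautomer control.

**Route**

Step 1
Reactants: 1 (2E,6E)-farnesyl bromide; 2 ethynylmagnesium bromide
Product: 3 (4E,8E)-5,9,13-trimethyltetradeca-4,8,12-trien-1-yne
Conditions: 2 (3 equiv), CuCl (10 mol %), THF, 0 → 45 °C
Reagents that add atoms: none
Why: Copper-catalysed allyl–alkynyl Grignard cross-coupling at the primary allylic carbon (SN2) should give the skipped enyne with the (E)-alkenes untouched, the excess of acetylide suppressing double allylation.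

Step 2
Reactants: 3 (4E,8E)-5,9,13-trimethyltetradeca-4,8,12-trien-1-yne
Product: 6 (2E,5E,9E)-3,6,10,14-tetramethylpentadeca-2,5,9,13-tetraen-1-ol, via dimethyl[(1E,4E,8E)-2,5,9,13-tetramethyltetradeca-1,4,8,12-tetraen-1-yl]alumane 4 (not isolated), via lithium butyl(dimethyl)[(1E,4E,8E)-2,5,9,13-tetramethyltetradeca-1,4,8,12-tetraen-1-yl]aluminate 5 (not isolated)
Conditions: Me3Al, Cp2ZrCl2 (25 mol %), CH2Cl2, 0 °C → rt; volatiles removed; n-BuLi, THF/hexane, −78 → 0 °C; (CH2O)n, rt
Reagents that add atoms: trimethylaluminium C[Al](C)C; paraformaldehyde (as formaldehyde) C=O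
Why: Negishi zirconium-catalysed syn-methylalumination places CH3 on the internal and Al on the terminal alkyne carbon, and the derived alanate should add to formaldehyde with retention of alkene geometry to give the (2E)-allylic alcohol, the trisubstituted alkenes being inert to carbometalation.

Step 3
Reactants: 6 (2E,5E,9E)-3,6,10,14-tetramethylpentadeca-2,5,9,13-tetraen-1-ol
Product: 7 methyl (2E,5E,9E)-3,6,10,14-tetramethylpentadeca-2,5,9,13-tetraen-1-yl carbonate
Conditions: ClCO2Me, pyridine, CH2Cl2, 0 °C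
Reagents that add atoms: methyl chloroformate COC(Cl)=O
Why: Routine O-acylation of a primary allylic alcohol installs the carbonate leaving group needed for allylic substitution.

Step 4
Reactants: 7 methyl (2E,5E,9E)-3,6,10,14-tetramethylpentadeca-2,5,9,13-tetraen-1-yl carbonate; 8 bis(pinacolato)diboron
Product: 9 2-[(3S,5E,9E)-3,6,10,14-tetramethylpentadeca-1,5,9,13-tetraen-3-yl]-4,4,5,5-tetramethyl-1,3,2-dioxaborolane
Conditions: Cu(OTf)2 (5 mol %), chiral sulfonate-bearing imidazolinium salt (NHC precursor, 5.5 mol %, antipode leading to 3S), NaOMe (0.8 equiv), DME, −30 °C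
Reagents that add atoms: none
Why: Copper-catalysed enantioselective allylic substitution (SN2′ borylation): the chiral NHC–Cu–Bpin species should add to one face of the (E)-trisubstituted alkene with boron at the γ-carbon and expel the carbonate, so that the ligand antipode and the (E)-geometry together set the tertiary C–B stereocentre as S and release the vinyl group.

Step 5
Reactants: 10 prop-2-en-1-ol (allyl alcohol); 11 N,N-diisopropylcarbamoyl chloride
Product: 12 prop-2-en-1-yl N,N-di(propan-2-yl)carbamate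
Conditions: pyridine, 90 °C
Reagents that add atoms: none
Why: O-Carbamoylation of a primary alcohol with a hindered carbamoyl chloride under the usual hot-pyridine conditions.

Step 6
Reactants: 12 prop-2-en-1-yl N,N-di(propan-2-yl)carbamate
Product: 13 (Z)-prop-1-en-1-yl N,N-di(propan-2-yl)carbamate
Conditions: t-BuOK (20 mol %), DMSO, rt
Reagents that add atoms: none
Why: Base-mediated allyl-to-propenyl prototropic isomerisation through the cisoid, cation-chelated oxyallyl anion should give the (Z)-enol carbamate as allyl ethers do, the hindered carbamate resisting tert-butoxide; the geometry does not reach the final product.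

Step 7
Reactants: 9 2-[(3S,5E,9E)-3,6,10,14-tetramethylpentadeca-1,5,9,13-tetraen-3-yl]-4,4,5,5-tetramethyl-1,3,2-dioxaborolane; 13 (Z)-prop-1-en-1-yl N,N-di(propan-2-yl)carbamate
Product: 17 (4R,6E,10E)-4-ethenyl-4,7,11,15-tetramethylhexadeca-6,10,14-trien-3-one, via (Z)-1-lithioprop-1-en-1-yl N,N-di(propan-2-yl)carbamate 14 (not isolated), via lithium {(1Z)-1-[(diisopropylcarbamoyl)oxy]prop-1-en-1-yl}[(3S,5E,9E)-3,6,10,14-tetramethylpentadeca-1,5,9,13-tetraen-3-yl](pinacolato)borate 15 (not isolated), via 2-[(2E,4R,6E,10E)-4-ethenyl-4,7,11,15-tetramethylhexadeca-2,6,10,14-tetraen-3-yl]-4,4,5,5-tetramethyl-1,3,2-dioxaborolane 16 (not isolated)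
Conditions: 13 (1.4 equiv), s-BuLi, TMEDA, THF, −78 °C; 9, −78 °C; MgBr2·OEt2, → rt, then 40 °C; NaOH, H2O2, THF/H2O, 0 °C → rt
Reagents that add atoms: hydrogen peroxide OO
Why: Proposed new method: carbamate-directed vinylic deprotonation of 13 gives the α-lithio enol carbamate 14, which adds to boron of 9 to form ate complex 15 with the C1–B bond in the alkene plane and anti to the carbamate C–O bond, and Mg(II)-assisted loss of carbamate is answered by a concerted 1,2-shift of C1 from boron to the carbenoid carbon (in-plane SN2-type displacement at sp2 carbon) to give alkenylboronate 16, which alkaline peroxide converts into the C2 ketone of 17. The closest known reaction types are the alkenylidene (vinylidene) homologation of boronic esters with α-haloalkenyllithiums or lithiated epoxysilanes, the 1,2-metalate rearrangement of α-metalated enol carbamates on copper with loss of carbamate, and the lithiation–borylation of tertiary pinacol boronic esters with sp3 α-lithio carbamates promoted by MgBr2; new here are the carbamate leaving group on an sp2 carbenoid carbon at boron and the tertiary allylic migrating group. No ring is closed. The C1 stereocentre of 17 is fixed by the configuration of the C–B bond of 9, because C1 moves with its bonding electron pair suprafacially within the four-coordinate ate complex (retention) and never becomes a carbanion, radical or cation. The step needs 1,2- in preference to allylic 1,3-migration and carbon in preference to pinacol-oxygen migration: the saturated boron of 15 has no vacant orbital for a borotropic or SE2′ course and no external electrophile is present to attack the vinyl terminus, and the electron-rich tertiary allylic carbon should migrate faster than an alkoxy oxygen.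

Step 8
Reactants: 17 (4R,6E,10E)-4-ethenyl-4,7,11,15-tetramethylhexadeca-6,10,14-trien-3-one
Product: 19 (5R,7E,11E)-5-ethenyl-2-hydroxy-3,5,8,12,16-pentamethylheptadeca-7,11,15-trien-4-one (mixture at C2 and C3), via lithium (2Z,4R,6E,10E)-4-ethenyl-4,7,11,15-tetramethylhexadeca-2,6,10,14-tetraen-3-olate 18 (not isolated)
Conditions: LDA (commercial solution), THF, −78 °C; MeCHO, −78 °C; aqueous quench at −78 °C
Reagents that add atoms: acetaldehyde CC=O
Why: Directed aldol addition of the only possible enolate of a tert-alkyl ethyl ketone (C1 is quaternary) forms the C3–C4 bond, and the two new carbinol and methine centres need no control because both are levelled in the following steps.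

Step 9
Reactants: 19 (5R,7E,11E)-5-ethenyl-2-hydroxy-3,5,8,12,16-pentamethylheptadeca-7,11,15-trien-4-one
Product: 20 (5R,7E,11E)-5-ethenyl-3,5,8,12,16-pentamethylheptadeca-7,11,15-triene-2,4-dione (C3 epimers and enol forms)
Conditions: Dess–Martin periodinane, NaHCO3, CH2Cl2, 0 °C → rt
Reagents that add atoms: none
Why: Dess–Martin oxidation of a β-hydroxy ketone to the β-diketone proceeds under buffered, non-acidic conditions that leave the four alkenes alone.

Step 10
Reactants: 20 (5R,7E,11E)-5-ethenyl-3,5,8,12,16-pentamethylheptadeca-7,11,15-triene-2,4-dione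
Product: 22 2-(trimethylsilyl)ethyl (6R,8E,12E)-6-ethenyl-4,6,9,13,17-pentamethyl-3,5-dioxooctadeca-8,12,16-trienoate, via dilithium (5R,7E,11E)-5-ethenyl-3,5,8,12,16-pentamethylheptadeca-1,3,7,11,15-pentaene-2,4-diolate 21 (not isolated)
Conditions: LDA (commercial solution, 3.2 equiv), THF, −78 → 0 °C; Teoc-OSu, −78 °C; aqueous quench
Reagents that add atoms: N-[2-(trimethylsilyl)ethoxycarbonyloxy]succinimide (Teoc-OSu) C[Si](C)(C)CCOC(=O)ON1C(=O)CCC1=O
Why: Harris–Weiler-type γ-acylation of a β-diketone dianion: after C3–H the only remaining α-hydrogens are those of the terminal methyl (C1 is quaternary), so the more reactive terminal carbanion should be alkoxycarbonylated to give the C5 ester, chosen as the fluoride-labile 2-(trimethylsilyl)ethyl ester.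

Step 11
Reactants: 22 2-(trimethylsilyl)ethyl (6R,8E,12E)-6-ethenyl-4,6,9,13,17-pentamethyl-3,5-dioxooctadeca-8,12,16-trienoate
Product: 23 2-(trimethylsilyl)ethyl (6R,8E,12E)-6-acetyl-4,6,9,13,17-pentamethyl-3,5-dioxooctadeca-8,12,16-trienoate
Conditions: PdCl2 (20 mol %), CuCl, O2 (1 atm), DMF/H2O 7:1, rt
Reagents that add atoms: water O
Why: Tsuji–Wacker oxidation: Markovnikov hydroxypalladation of the only monosubstituted alkene followed by β-hydride elimination should give the C6 methyl ketone, the trisubstituted chain alkenes not competing for Pd(II).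

Step 12
Reactants: 23 2-(trimethylsilyl)ethyl (6R,8E,12E)-6-acetyl-4,6,9,13,17-pentamethyl-3,5-dioxooctadeca-8,12,16-trienoate
Product: 25 2-(trimethylsilyl)ethyl (3R)-6-hydroxy-2,3,5-trimethyl-4-oxo-3-[(2E,6E)-3,7,11-trimethyldodeca-2,6,10-trien-1-yl]cyclohexa-1,5-diene-1-carboxylate, via 2-(trimethylsilyl)ethyl (3R)-2-hydroxy-2,3,5-trimethyl-4,6-dioxo-3-[(2E,6E)-3,7,11-trimethyldodeca-2,6,10-trien-1-yl]cyclohexane-1-carboxylate 24 (not isolated)
Conditions: Et3N, CH2Cl2, 4 Å MS, rt → 40 °C; aq. citric acid work-up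
Reagents that add atoms: none
Why: Intramolecular Knoevenagel-type aldol–dehydration of the kind that turns 3,5,7-triketo esters into resorcylates: the C5 enolate should attack the C6 ketone in a 6-(enolendo)-exo-trig closure, E1cB loss of water gives C5=C6, enolisation of C3–H gives the hydrogen-bonded cross-conjugated enol, and the non-nucleophilic base spares the quaternary C1, which cannot epimerise.

Step 13
Reactants: 25 2-(trimethylsilyl)ethyl (3R)-6-hydroxy-2,3,5-trimethyl-4-oxo-3-[(2E,6E)-3,7,11-trimethyldodeca-2,6,10-trien-1-yl]cyclohexa-1,5-diene-1-carboxylate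
Product: 26 (3R)-6-hydroxy-2,3,5-trimethyl-4-oxo-3-[(2E,6E)-3,7,11-trimethyldodeca-2,6,10-trien-1-yl]cyclohexa-1,5-diene-1-carboxylic acid (CID137333727)
Conditions: TBAF, THF, 0 °C → rt; cold dilute aq. HCl to pH 3
Reagents that add atoms: none
Why: Fluoride attack on silicon triggers β-fragmentation of the 2-(trimethylsilyl)ethyl ester at room temperature, freeing the carboxylate without acid strong enough to cyclise the polyene or heat that could decarboxylate the β-keto-acid-like product.

**Compound list**

1 | (2E,6E)-farnesyl bromide | CC(C)=CCC/C(C)=C/CC/C(C)=C/CBr | starting material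
2 | ethynylmagnesium bromide | C#C[Mg]Br | starting material
3 | (4E,8E)-5,9,13-trimethyltetradeca-4,8,12-trien-1-yne | CC(C)=CCC/C(C)=C/CC/C(C)=C/CC#C | intermediate
4 | dimethyl[(1E,4E,8E)-2,5,9,13-tetramethyltetradeca-1,4,8,12-tetraen-1-yl]alumane | CC(C)=CCC/C(C)=C/CC/C(C)=C/C/C(C)=C/[Al](C)C | intermediate (not isolated)
5 | lithium butyl(dimethyl)[(1E,4E,8E)-2,5,9,13-tetramethyltetradeca-1,4,8,12-tetraen-1-yl]aluminate | CC(C)=CCC/C(C)=C/CC/C(C)=C/C/C(C)=C/[Al-](C)(C)CCCC.[Li+] | intermediate (not isolated)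
6 | (2E,5E,9E)-3,6,10,14-tetramethylpentadeca-2,5,9,13-tetraen-1-ol | CC(C)=CCC/C(C)=C/CC/C(C)=C/C/C(C)=C/CO | intermediate
7 | methyl (2E,5E,9E)-3,6,10,14-tetramethylpentadeca-2,5,9,13-tetraen-1-yl carbonate | CC(C)=CCC/C(C)=C/CC/C(C)=C/C/C(C)=C/COC(=O)OC | intermediate
8 | bis(pinacolato)diboron | CC1(C)OB(OC1(C)C)B1OC(C)(C)C(C)(C)O1 | starting material
9 | 2-[(3S,5E,9E)-3,6,10,14-tetramethylpentadeca-1,5,9,13-tetraen-3-yl]-4,4,5,5-tetramethyl-1,3,2-dioxaborolane | CC(C)=CCC/C(C)=C/CC/C(C)=C/C[C@](C)(C=C)B1OC(C)(C)C(C)(C)O1 | intermediate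
10 | prop-2-en-1-ol (allyl alcohol) | C=CCO | starting material
11 | N,N-diisopropylcarbamoyl chloride | CC(C)N(C(C)C)C(Cl)=O | starting material
12 | prop-2-en-1-yl N,N-di(propan-2-yl)carbamate | C=CCOC(=O)N(C(C)C)C(C)C | intermediate
13 | (Z)-prop-1-en-1-yl N,N-di(propan-2-yl)carbamate | C/C=C\OC(=O)N(C(C)C)C(C)C | intermediate
14 | (Z)-1-lithioprop-1-en-1-yl N,N-di(propan-2-yl)carbamate | C/C=C(\OC(=O)N(C(C)C)C(C)C)[Li] | intermediate (not isolated)
15 | lithium {(1Z)-1-[(diisopropylcarbamoyl)oxy]prop-1-en-1-yl}[(3S,5E,9E)-3,6,10,14-tetramethylpentadeca-1,5,9,13-tetraen-3-yl](pinacolato)borate | CC(C)=CCC/C(C)=C/CC/C(C)=C/C[C@](C)(C=C)[B-]1(OC(C)(C)C(C)(C)O1)/C(OC(=O)N(C(C)C)C(C)C)=C/C.[Li+] | intermediate (not isolated)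
16 | 2-[(2E,4R,6E,10E)-4-ethenyl-4,7,11,15-tetramethylhexadeca-2,6,10,14-tetraen-3-yl]-4,4,5,5-tetramethyl-1,3,2-dioxaborolane | CC(C)=CCC/C(C)=C/CC/C(C)=C/C[C@](C)(C=C)/C(B1OC(C)(C)C(C)(C)O1)=C/C | intermediate (not isolated)
17 | (4R,6E,10E)-4-ethenyl-4,7,11,15-tetramethylhexadeca-6,10,14-trien-3-one | CC(C)=CCC/C(C)=C/CC/C(C)=C/C[C@](C)(C=C)C(=O)CC | intermediate
18 | lithium (2Z,4R,6E,10E)-4-ethenyl-4,7,11,15-tetramethylhexadeca-2,6,10,14-tetraen-3-olate | CC(C)=CCC/C(C)=C/CC/C(C)=C/C[C@](C)(C=C)/C(O[Li])=C/C | intermediate (not isolated)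
19 | (5R,7E,11E)-5-ethenyl-2-hydroxy-3,5,8,12,16-pentamethylheptadeca-7,11,15-trien-4-one (mixture at C2, C3) | CC(C)=CCC/C(C)=C/CC/C(C)=C/C[C@](C)(C=C)C(=O)C(C)C(C)O | intermediate
20 | (5R,7E,11E)-5-ethenyl-3,5,8,12,16-pentamethylheptadeca-7,11,15-triene-2,4-dione | CC(C)=CCC/C(C)=C/CC/C(C)=C/C[C@](C)(C=C)C(=O)C(C)C(C)=O | intermediate
21 | dilithium (5R,7E,11E)-5-ethenyl-3,5,8,12,16-pentamethylheptadeca-1,3,7,11,15-pentaene-2,4-diolate | CC(C)=CCC/C(C)=C/CC/C(C)=C/C[C@](C)(C=C)C([O-])=C(C)C([O-])=C.[Li+].[Li+] | intermediate (not isolated)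
22 | 2-(trimethylsilyl)ethyl (6R,8E,12E)-6-ethenyl-4,6,9,13,17-pentamethyl-3,5-dioxooctadeca-8,12,16-trienoate | CC(C)=CCC/C(C)=C/CC/C(C)=C/C[C@](C)(C=C)C(=O)C(C)C(=O)CC(=O)OCC[Si](C)(C)C | intermediate
23 | 2-(trimethylsilyl)ethyl (6R,8E,12E)-6-acetyl-4,6,9,13,17-pentamethyl-3,5-dioxooctadeca-8,12,16-trienoate | CC(C)=CCC/C(C)=C/CC/C(C)=C/C[C@](C)(C(C)=O)C(=O)C(C)C(=O)CC(=O)OCC[Si](C)(C)C | intermediate
24 | 2-(trimethylsilyl)ethyl (3R)-2-hydroxy-2,3,5-trimethyl-4,6-dioxo-3-[(2E,6E)-3,7,11-trimethyldodeca-2,6,10-trien-1-yl]cyclohexane-1-carboxylate | CC(C)=CCC/C(C)=C/CC/C(C)=C/C[C@@]1(C)C(=O)C(C)C(=O)C(C(=O)OCC[Si](C)(C)C)C1(C)O | intermediate (not isolated)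
25 | 2-(trimethylsilyl)ethyl (3R)-6-hydroxy-2,3,5-trimethyl-4-oxo-3-[(2E,6E)-3,7,11-trimethyldodeca-2,6,10-trien-1-yl]cyclohexa-1,5-diene-1-carboxylate | CC(C)=CCC/C(C)=C/CC/C(C)=C/C[C@@]1(C)C(=O)C(C)=C(O)C(C(=O)OCC[Si](C)(C)C)=C1C | intermediate
26 | (3R)-6-hydroxy-2,3,5-trimethyl-4-oxo-3-[(2E,6E)-3,7,11-trimethyldodeca-2,6,10-trien-1-yl]cyclohexa-1,5-diene-1-carboxylic acid | CC(C)=CCC/C(C)=C/CC/C(C)=C/C[C@@]1(C)C(=O)C(C)=C(O)C(C(=O)O)=C1C | target

**Step count**

Total: 13 steps. Longest linear sequence: 11 steps (steps 1–4 and 7–13, from farnesyl bromide); steps 5 and 6 form the two-step side branch to the enol carbamate.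

**Steps most likely to fail, with fallbacks**

Step 7 (Proposed new method). The sp2 C–O bond of the ate complex may fail to ionise before the hindered complex reverts to its components. A pinacol oxygen or the allyl terminus may also migrate in place of C1. The fallback uses known Matteson chemistry and keeps the same stereoretentive boron-to-carbon shift from C1, but onto an sp3 chloride carbenoid. It sets out from 9. Dichloromethyllithium (CH2Cl2, n-BuLi, THF, −100 °C), then ZnCl2 and warming, should give 2-[(2R,4E,8E)-1-chloro-2-ethenyl-2,5,9,13-tetramethyltetradeca-4,8,12-trien-1-yl]-4,4,5,5-tetramethyl-1,3,2-dioxaborolane F1. Ethylmagnesium bromide then displaces chloride through a second boronate rearrangement to give 2-[(4S,6E,10E)-4-ethenyl-4,7,11,15-tetramethylhexadeca-6,10,14-trien-3-yl]-4,4,5,5-tetramethyl-1,3,2-dioxaborolane F2. Alkaline hydrogen peroxide gives (4R,6E,10E)-4-ethenyl-4,7,11,15-tetramethylhexadeca-6,10,14-trien-3-ol F3, and Dess–Martin oxidation comes back to the route at 17.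

Step 11. Hydroxypalladation may occur at the terminal carbon of the neopentyl-type vinyl group next to a carbonyl, giving aldehyde. Palladium and copper may be sequestered by the β-dicarbonyl unit, and the enol carbon may attack the coordinated alkene before water does. The fallback makes that last process the intended one. It sets out from 22 and uses palladium(II)-catalysed intramolecular oxidative alkylation of a 4-pentenyl β-keto ester [PdCl2(MeCN)2 cat., CuCl2, dioxane, rt]. The C5 enol carbon attacks the internal vinyl carbon in a 6-exo closure that fixes the regiochemistry by ring size. β-Hydride elimination gives 2-(trimethylsilyl)ethyl (3R)-3,5-dimethyl-2-methylidene-4,6-dioxo-3-[(2E,6E)-3,7,11-trimethyldodeca-2,6,10-trien-1-yl]cyclohexane-1-carboxylate F4, which should tautomerise into conjugation and come back to the route at 25, passing over 23 and 24.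

Step 4. Facial discrimination between the CH3 and CH2 substituents of the (E)-alkene may be insufficient, or linear (SN2) borylation may compete. The fallback replaces catalyst control by a stereospecific lithiation–borylation of a secondary allylic carbamate. It sets out from 1, 8 and 11. Palladium-catalysed borylation of 1 with 8 [Pd2(dba)3 cat., THF, 50 °C] gives 4,4,5,5-tetramethyl-2-[(2E,6E)-3,7,11-trimethyldodeca-2,6,10-trien-1-yl]-1,3,2-dioxaborolane F5. Commercial (S)-but-3-en-2-ol and 11 (pyridine, 90 °C) give (2S)-but-3-en-2-yl N,N-di(propan-2-yl)carbamate F6. α-Lithiation of F6 (s-BuLi, TMEDA, Et2O, −78 °C), α-selective borylation with F5 and MgBr2-promoted 1,2-shift of the farnesyl group should come back to the route at 9. The (S)-carbamate is chosen on the usual course: lithiation and borylation with retention, migration with inversion at the carbamate carbon.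

**Further compounds**

F1 | step 7 | 2-[(2R,4E,8E)-1-chloro-2-ethenyl-2,5,9,13-tetramethyltetradeca-4,8,12-trien-1-yl]-4,4,5,5-tetramethyl-1,3,2-dioxaborolane | CC(C)=CCC/C(C)=C/CC/C(C)=C/C[C@](C)(C=C)C(Cl)B1OC(C)(C)C(C)(C)O1
F2 | step 7 | 2-[(4S,6E,10E)-4-ethenyl-4,7,11,15-tetramethylhexadeca-6,10,14-trien-3-yl]-4,4,5,5-tetramethyl-1,3,2-dioxaborolane | CC(C)=CCC/C(C)=C/CC/C(C)=C/C[C@](C)(C=C)C(CC)B1OC(C)(C)C(C)(C)O1
F3 | step 7 | (4R,6E,10E)-4-ethenyl-4,7,11,15-tetramethylhexadeca-6,10,14-trien-3-ol | CC(C)=CCC/C(C)=C/CC/C(C)=C/C[C@](C)(C=C)C(O)CC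
F4 | step 11 | 2-(trimethylsilyl)ethyl (3R)-3,5-dimethyl-2-methylidene-4,6-dioxo-3-[(2E,6E)-3,7,11-trimethyldodeca-2,6,10-trien-1-yl]cyclohexane-1-carboxylate | CC(C)=CCC/C(C)=C/CC/C(C)=C/C[C@@]1(C)C(=O)C(C)C(=O)C(C(=O)OCC[Si](C)(C)C)C1=C
F5 | step 4 | 4,4,5,5-tetramethyl-2-[(2E,6E)-3,7,11-trimethyldodeca-2,6,10-trien-1-yl]-1,3,2-dioxaborolane | CC(C)=CCC/C(C)=C/CC/C(C)=C/CB1OC(C)(C)C(C)(C)O1
F6 | step 4 | (2S)-but-3-en-2-yl N,N-di(propan-2-yl)carbamate | C[C@@H](C=C)OC(=O)N(C(C)C)C(C)C
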